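**Assumption:** 3-(2-hydroxy-3-methylphenyl)propanoic acid (1) is taken as a catalogue phenol acid; if it is not, it is one hydrogenation in aqueous NaOH away from 8-methylcoumarin.

**Plan**
- Retrosynthetic cuts: oxane C–O and C–Br (bromoetherification of a homoprenyl tertiary alcohol); side-chain C=C (Wittig on a lactol); ring C–Cl and C–Br (from a 1-methylcyclohexene). With the cyclohexane numbered C1 (CH bearing the oxane), C2 (CH2), C3 (CHBr), C4 (CMeCl), C5, C6, the last cuts are C1–C6 and C4–C5, which remove C5–C6 as ethylene.
- Enabling feature: C1 and C4 are 1,4-related and joined on one side only by the plain C5–C6 unit, and C1 carries a carbinol carbon with a methyl. So C1, C2, C3, C4, the oxane quaternary carbon and its methyl are the six ring carbons of an ortho-quinol spirolactone (a cyclohexa-2,4-dienone from a dearomatised phenol), whose diene takes up ethylene.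
- Forward order: phenol acid → spirolactone dienone → bicyclo[2.2.2]octenone (new carbocycle) → scission of the old arene bond C(=O)–C(Me), which turns the former carbonyl carbon into the quaternary methyl and moves the alkene to C3=C4 → ring Cl/Br → lactol and Wittig → oxane ring.
- Stereochemistry: the spiro C–O centre from a chiral aryl iodide catalyst; ring C1 from the oxygen-face selectivity of the cycloaddition; C3/C4 from diaxial chlorohydrin formation, neighbouring-group bromination and diaxial-to-diequatorial halogen interchange; the oxane CHBr from a chair bromoetherification.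

Key step: step 2

**Step 1**
Reactants: 1 3-(2-hydroxy-3-methylphenyl)propanoic acid
Product: 2 (5R)-7-methyl-1-oxaspiro[4.5]deca-7,9-diene-2,6-dione
Conditions: chiral aryl iodide 2-iodo-1,3-bis[1-(mesitylcarbamoyl)ethoxy]benzene (10 mol %, the enantiomer that delivers 5R), mCPBA (1.3 equiv), CH2Cl2–HFIP, −20 °C
Reagents that add atoms: none
Why: mCPBA should oxidise the aryl iodide to a trivalent iodine species that activates the phenol oxygen, and the tethered carboxylate then attacks the side-chain-bearing ortho carbon inside the chiral ligand sphere (catalytic asymmetric oxidative dearomatising spirolactonisation), which sets the spiro C–O centre (the future oxane quaternary carbon), while the C7 methyl should slow dimerisation of the dienone.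

**Step 2**
Reactants: 2 (5R)-7-methyl-1-oxaspiro[4.5]deca-7,9-diene-2,6-dione; 3 ethylene
Product: 4 (1R,2R,4S)-4-methylspiro[bicyclo[2.2.2]oct-5-ene-2,2'-oxolane]-3,5'-dione
Conditions: ethylene (40 bar), PhMe, 70 °C, autoclave
Reagents that add atoms: none
Why: The step is a thermal concerted suprafacial [4+2] cycloaddition (Diels–Alder) between the s-cis-locked C7=C8–C9=C10 diene of the cyclohexa-2,4-dienone and ethylene. The closest known reaction type is the Diels–Alder reaction of ortho-quinol derivatives and masked ortho-benzoquinones (6,6-disubstituted cyclohexa-2,4-dienones) with alkenes to give bicyclo[2.2.2]octenones. It closes the new six-membered carbocycle (C10, C9, C8, C7 and the two ethylene carbons, the future cyclohexane) in one intermolecular [π4s+π2s] event that forms both C–C bonds at once. The two new stereocentres are the bridgeheads, and both follow from π-facial selectivity alone: ethylene should add to the dienone face syn to the lactone oxygen and anti to the lactone CH2 of the spiro carbon (the usual syn-to-oxygen preference of ortho-quinol dienones), which gives the ring CH the (R) configuration required relative to the spiro centre. Ethylene is symmetric, so no regio- or endo/exo selectivity is needed; the competing dimerisation and rearomatisation of the dienone should be held back by the C7 methyl, the ethylene pressure and the moderate temperature.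

**Step 3**
Reactants: 4 (1R,2R,4S)-4-methylspiro[bicyclo[2.2.2]oct-5-ene-2,2'-oxolane]-3,5'-dione
Product: 5 (1R,2R,4S)-3-hydroxy-4-methylspiro[bicyclo[2.2.2]oct-5-ene-2,2'-oxolan]-5'-one (either C3 epimer)
Conditions: NaBH4, CeCl3·7H2O, MeOH, −40 °C
Reagents that add atoms: none
Why: Luche-type 1,2-reduction of the non-enolisable bridge ketone should leave the lactone untouched at low temperature and gives the homoallylic alcohol needed for fragmentation; the carbinol configuration does not matter because this carbon becomes CH=O in step 4.

**Step 4**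
Reactants: 5 (1R,2R,4S)-3-hydroxy-4-methylspiro[bicyclo[2.2.2]oct-5-ene-2,2'-oxolan]-5'-one
Product: 6 (2R)-2-[(1R)-4-methylcyclohex-3-en-1-yl]-5-oxooxolane-2-carbaldehyde
Conditions: (n-Bu4N)2CeCl6 (5 mol %), 2,4,6-(i-Pr)3C6H2SH (20 mol %), MeCN, 400 nm LED, 25 °C
Reagents that add atoms: none
Why: The tetravalent cerium alkoxide should give the alkoxy radical on irradiation (ligand-to-metal charge transfer), β-scission then breaks the C3–C4 bond because that releases a tertiary allylic radical and the bicyclic strain (radical ring-opening of a cycloalkanol), and the thiol returns hydrogen to the less hindered allyl terminus, so the redox-neutral isomerisation should give the aldehyde and the trisubstituted C3=C4 ring alkene without touching the two stereocentres.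

**Step 5**
Reactants: 6 (2R)-2-[(1R)-4-methylcyclohex-3-en-1-yl]-5-oxooxolane-2-carbaldehyde
Product: 7 (5R)-5-(1,3-dithiolan-2-yl)-5-[(1R)-4-methylcyclohex-3-en-1-yl]oxolan-2-one
Conditions: HSCH2CH2SH, BF3·OEt2 (cat.), CH2Cl2, 0 °C
Reagents that add atoms: ethane-1,2-dithiol, SCCS
Why: Lewis-acid thioacetalisation of the non-enolisable aldehyde should proceed without affecting the lactone or the trisubstituted alkene (first half of a Mozingo reduction).

**Step 6**
Reactants: 7 (5R)-5-(1,3-dithiolan-2-yl)-5-[(1R)-4-methylcyclohex-3-en-1-yl]oxolan-2-one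
Product: 8 (5R)-5-methyl-5-[(1R)-4-methylcyclohex-3-en-1-yl]oxolan-2-one
Conditions: Raney Ni (W-2, acetone-deactivated), EtOH, 25 °C
Reagents that add atoms: none
Why: Raney Ni hydrogenolysis of both C–S bonds (Mozingo reduction) should turn the former phenol carbonyl carbon into the quaternary methyl; it is preferred to hydrazone-based reductions, which risk β-elimination of the lactone oxygen, and the deactivated catalyst should spare the trisubstituted alkene.

**Step 7**
Reactants: 8 (5R)-5-methyl-5-[(1R)-4-methylcyclohex-3-en-1-yl]oxolan-2-one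
Product: 9 (5R)-5-[(1R,3S,4S)-3-chloro-4-hydroxy-4-methylcyclohexyl]-5-methyloxolan-2-one
Conditions: N-chlorosuccinimide, THF–H2O, 0 °C to 25 °C
Reagents that add atoms: N-chlorosuccinimide, O=C1CCC(=O)N1Cl; water, O
Why: Electrophilic chlorine should add to C3 from the face trans to the equatorial C1 substituent and water should open the chloronium at the tertiary C4 in the anti, diaxial (Fürst–Plattner) and Markovnikov sense (halohydrin formation on a 4-substituted 1-methylcyclohexene), giving axial tertiary OH cis and axial Cl trans to the C1 substituent.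

**Step 8**
Reactants: 9 (5R)-5-[(1R,3S,4S)-3-chloro-4-hydroxy-4-methylcyclohexyl]-5-methyloxolan-2-one
Product: 11 (5R)-5-[(1R,3R,4R)-3-bromo-4-chloro-4-methylcyclohexyl]-5-methyloxolan-2-one, via diaxial 4-bromo-3-chloro lactone 10 (not isolated)
Conditions: Me3SiBr, CH2Cl2, −30 °C to 0 °C; evaporate; MeNO2, 80 °C
Reagents that add atoms: bromotrimethylsilane, C[Si](C)(C)Br
Why: Me3SiBr should ionise the tertiary C4–O bond with participation of the anti-periplanar axial C3–Cl, so bromide enters C4 with retention to give 10, and heating in a polar solvent should then drive the diaxial-to-diequatorial 1,2-interchange of vicinal halogens (dihalide mutarotation through a bridged halonium–halide ion pair), each halogen moving to the neighbouring carbon on its own face, which leaves tertiary Cl equatorial and trans, and Br equatorial and cis, to the C1 substituent.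

**Step 9**
Reactants: 11 (5R)-5-[(1R,3R,4R)-3-bromo-4-chloro-4-methylcyclohexyl]-5-methyloxolan-2-one
Product: 12 (5R)-5-[(1R,3R,4R)-3-bromo-4-chloro-4-methylcyclohexyl]-5-methyloxolan-2-ol (anomer mixture)
Conditions: i-Bu2AlH (1.1 equiv), CH2Cl2, −78 °C; KNaC4H4O6 (aq)
Reagents that add atoms: none
Why: Partial reduction of the lactone should stop at the lactol because the tetrahedral aluminium acetal is stable at −78 °C, and the alkyl halides are inert to the hydride at this temperature.

**Step 10**
Reactants: 12 (5R)-5-[(1R,3R,4R)-3-bromo-4-chloro-4-methylcyclohexyl]-5-methyloxolan-2-ol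
Product: 13 (2R)-2-[(1R,3R,4R)-3-bromo-4-chloro-4-methylcyclohexyl]-6-methylhept-5-en-2-ol
Conditions: i-PrPPh3I (3 equiv), n-BuLi (3 equiv), THF, 0 °C; then 12, 0 °C to 25 °C
Reagents that add atoms: isopropyltriphenylphosphonium iodide, CC(C)[P+](c1ccccc1)(c1ccccc1)c1ccccc1.[I-]
Why: Wittig olefination of the open hydroxy-aldehyde form of the lactol with the non-stabilised isopropylidene ylide should give the trisubstituted alkene and free the tertiary alcohol, while the equatorial ring halides, which have no anti-periplanar ring hydrogen, should resist elimination.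

**Step 11**
Reactants: 13 (2R)-2-[(1R,3R,4R)-3-bromo-4-chloro-4-methylcyclohexyl]-6-methylhept-5-en-2-ol
Product: 14 deoxycaespitol, (3S,6R)-3-bromo-6-[(1R,3R,4R)-3-bromo-4-chloro-4-methylcyclohexyl]-2,2,6-trimethyloxane
Conditions: 2,4,4,6-tetrabromocyclohexa-2,5-dienone, MeNO2, 0 °C
Reagents that add atoms: 2,4,4,6-tetrabromocyclohexa-2,5-dienone, O=C1C(Br)=CC(Br)(Br)C=C1Br
Why: Electrophilic bromine should form the bromonium on the only alkene and the tertiary hydroxyl should open it at the dimethyl-substituted carbon (6-endo, Markovnikov bromoetherification) through a chair transition state with the cyclohexyl group equatorial and the quaternary methyl axial, which places Br equatorial and trans to the cyclohexyl group (3S relative to 6R).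

**Compound list**
1 | 3-(2-hydroxy-3-methylphenyl)propanoic acid | Cc1cccc(CCC(=O)O)c1O | starting material
2 | (5R)-7-methyl-1-oxaspiro[4.5]deca-7,9-diene-2,6-dione | CC1=CC=C[C@]2(CCC(=O)O2)C1=O | intermediate
3 | ethylene | C=C | starting material
4 | (1R,2R,4S)-4-methylspiro[bicyclo[2.2.2]oct-5-ene-2,2'-oxolane]-3,5'-dione | C[C@]12CC[C@H](C=C1)[C@]3(CCC(=O)O3)C2=O | intermediate
5 | (1R,2R,4S)-3-hydroxy-4-methylspiro[bicyclo[2.2.2]oct-5-ene-2,2'-oxolan]-5'-one (either C3 epimer) | C[C@]12CC[C@H](C=C1)[C@]3(CCC(=O)O3)C2O | intermediate
6 | (2R)-2-[(1R)-4-methylcyclohex-3-en-1-yl]-5-oxooxolane-2-carbaldehyde | O=C1CC[C@](C=O)([C@@H]2CCC(C)=CC2)O1 | intermediate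
7 | (5R)-5-(1,3-dithiolan-2-yl)-5-[(1R)-4-methylcyclohex-3-en-1-yl]oxolan-2-one | O=C1CC[C@](C2SCCS2)([C@@H]3CCC(C)=CC3)O1 | intermediate
8 | (5R)-5-methyl-5-[(1R)-4-methylcyclohex-3-en-1-yl]oxolan-2-one | O=C1CC[C@](C)([C@@H]2CCC(C)=CC2)O1 | intermediate
9 | (5R)-5-[(1R,3S,4S)-3-chloro-4-hydroxy-4-methylcyclohexyl]-5-methyloxolan-2-one | O=C1CC[C@](C)([C@@H]2CC[C@](C)(O)[C@@H](Cl)C2)O1 | intermediate
10 | (5R)-5-[(1R,3S,4S)-4-bromo-3-chloro-4-methylcyclohexyl]-5-methyloxolan-2-one (halogens trans-diaxial; not isolated) | O=C1CC[C@](C)([C@@H]2CC[C@](C)(Br)[C@@H](Cl)C2)O1 | intermediate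
11 | (5R)-5-[(1R,3R,4R)-3-bromo-4-chloro-4-methylcyclohexyl]-5-methyloxolan-2-one | O=C1CC[C@](C)([C@@H]2CC[C@@](C)(Cl)[C@H](Br)C2)O1 | intermediate
12 | (5R)-5-[(1R,3R,4R)-3-bromo-4-chloro-4-methylcyclohexyl]-5-methyloxolan-2-ol (anomer mixture) | OC1CC[C@](C)([C@@H]2CC[C@@](C)(Cl)[C@H](Br)C2)O1 | intermediate
13 | (2R)-2-[(1R,3R,4R)-3-bromo-4-chloro-4-methylcyclohexyl]-6-methylhept-5-en-2-ol | CC(C)=CCC[C@@](C)(O)[C@@H]1CC[C@@](C)(Cl)[C@H](Br)C1 | intermediate
14 | deoxycaespitol, (3S,6R)-3-bromo-6-[(1R,3R,4R)-3-bromo-4-chloro-4-methylcyclohexyl]-2,2,6-trimethyloxane | CC1(C)O[C@@](C)([C@@H]2CC[C@@](C)(Cl)[C@H](Br)C2)CC[C@@H]1Br | target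

**Total step count:** 11
**Longest linear sequence:** 11 steps (1 → 14)

**Steps most likely to fail**

Step 8. The tertiary bromide may lose HBr (E1 elimination) instead of undergoing the halogen interchange, or the interchange may stop at an equilibrium mixture. Fallback, setting out from 8 and returning at 11: bromine addition (Br2, CH2Cl2, −78 °C) should give the trans-diaxial dibromide (5R)-5-[(1R,3S,4S)-3,4-dibromo-4-methylcyclohexyl]-5-methyloxolan-2-one F3. Heating (PhCl, 110 °C) should equilibrate it to the diequatorial dibromide (5R)-5-[(1R,3R,4R)-3,4-dibromo-4-methylcyclohexyl]-5-methyloxolan-2-one F4. Silver-assisted removal of the tertiary bromide (AgOSO2CF3, CH2Cl2, −60 °C, then Et4NCl) should pass through the bromonium bridged on the face of the C3 bromine, which chloride opens at C4 from the opposite face, giving 11 with retention.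

Step 4. β-Scission may break the bond to the spiro carbon instead of the allylic bridgehead, or hydrogen may be returned to the tertiary allyl terminus so that the alkene stays out of the C3=C4 position. Fallback, setting out from 5 and returning at 6: hypoiodite fragmentation (PhI(OAc)2, I2, cyclohexane, visible light) should give the allylic iodide of 6, (2R)-2-[(1S)-2-iodo-4-methylcyclohex-3-en-1-yl]-5-oxooxolane-2-carbaldehyde F2, by iodine capture at the less hindered allyl terminus. Radical reduction (n-Bu3SnH, Et3B, air, PhMe, 0 °C) then removes the iodine to give 6.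

Step 2. Cycloaddition of unactivated ethylene may be too slow, so that dimerisation or rearomatisation of the dienone takes over, and the facial selectivity may erode at the temperature needed. Fallback, setting out from 2 and returning at 4: the electron-rich ethylene surrogate phenyl vinyl sulfide (PhMe, 25 °C to 50 °C) should add in the inverse-demand sense on the same oxygen face to give the 8-(phenylsulfanyl) derivative of 4, 4-methyl-8-(phenylsulfanyl)spiro[bicyclo[2.2.2]oct-5-ene-2,2'-oxolane]-3,5'-dione F1 (sulfur on the CH next to the methyl-bearing bridgehead, either epimer). Desulfurisation with acetone-deactivated Raney Ni then gives 4.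

**Further compounds**
F1 | step 2 | 4-methyl-8-(phenylsulfanyl)spiro[bicyclo[2.2.2]oct-5-ene-2,2'-oxolane]-3,5'-dione (bridgeheads and spiro centre as in 4, C8 either epimer) | C[C@]12C(Sc3ccccc3)C[C@H](C=C1)[C@]4(CCC(=O)O4)C2=O
F2 | step 4 | (2R)-2-[(1S)-2-iodo-4-methylcyclohex-3-en-1-yl]-5-oxooxolane-2-carbaldehyde (ring CH and lactone centre as in 6, C–I either epimer) | O=C1CC[C@](C=O)([C@@H]2CCC(C)=CC2I)O1
F3 | step 8 | (5R)-5-[(1R,3S,4S)-3,4-dibromo-4-methylcyclohexyl]-5-methyloxolan-2-one | O=C1CC[C@](C)([C@@H]2CC[C@](C)(Br)[C@@H](Br)C2)O1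
F4 | step 8 | (5R)-5-[(1R,3R,4R)-3,4-dibromo-4-methylcyclohexyl]-5-methyloxolan-2-one | O=C1CC[C@](C)([C@@H]2CC[C@@](C)(Br)[C@H](Br)C2)O1
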